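**Retrosynthetic overview**

1. The target is methyl (13R)-17-acetoxy-3β-hydroxylabd-7-en-15-oate; the last step is selective acetylation of the primary C17–OH of the 3β,17-diol.
2. Key disconnection is C3–C4, closing ring A last: a tertiary C4 radical adds to a C3 aldehyde. The same operation creates the C7=C8 alkene and frees C17–OH, by titanocene opening of a C8/C17 spiro-epoxide and rupture of a temporary C4–C7 bond.
3. Enabling feature: in ring B, C7 lies 1,3 to C5, C5 carries the CMe2 carbon C4, and C8 carries the oxygenated C17. C4–C5–C6–C7 can therefore be the cyclobutane of a pinane, and (1R,5R)-verbenone supplies ring B (C5–C10), C20, C4, C18, C19 and the C5 stereocentre.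
4. Order: ring B (as the pinane) from verbenone; C10 quaternary centre by cuprate addition anti to the CMe2 bridge; C9 side chain (C11–C15, C13 from (R)-monomethyl 3-methylglutarate) by aldol condensation and face-selective hydrogenation; C17 by sulfonium ylide; ring A in the cascade.

Key step: step 8

Assumption: (1R,5R)-(+)-verbenone and (R)-monomethyl 3-methylglutarate are taken as purchasable, enantiopure materials; the spiro-epoxide configuration drawn for 12 and 13 is the expected one but is of no consequence, since C8 becomes planar in step 8.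

**Step 1**
Reactants: 1 (R)-monomethyl 3-methylglutarate
Product: 2 methyl (3R)-5-hydroxy-3-methylpentanoate
Conditions: BH3·SMe2, THF, 0 °C to rt; then H2O
Reagents that add atoms: none
Why: Chemoselective borane reduction of a carboxylic acid (via the acyloxyborane) in the presence of a methyl ester; the C3 stereocentre is not touched.

**Step 2**
Reactants: 2 methyl (3R)-5-hydroxy-3-methylpentanoate
Product: 3 methyl (3R)-3-methyl-5-oxopentanoate
Conditions: TEMPO (10 mol %), PhI(OAc)2, CH2Cl2, rt
Reagents that add atoms: none
Why: Oxoammonium (TEMPO) oxidation of a primary alcohol stops at the aldehyde and should be faster than lactonization of the hydroxy ester.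

**Step 3**
Reactants: 4 (1R,5R)-(+)-verbenone; 5 benzyl 3-bromopropyl ether
Product: 7 (1R,4R,5R)-4-[3-(benzyloxy)propyl]-4,6,6-trimethylbicyclo[3.1.1]heptan-2-one, via [3-(benzyloxy)propyl]magnesium bromide 6 (not isolated)
Conditions: 5, Mg, THF; then CuBr·SMe2 (10 mol %), 4, THF, −40 to 0 °C; H2O
Reagents that add atoms: none
Why: Copper-catalysed conjugate addition of a Grignard reagent to the strained β,β-disubstituted enone; attack on the methyl-bearing β-carbon from the methylene-bridge face, anti to the CMe2 bridge, sets the quaternary centre (C10 of the target) with the new chain trans to the CMe2 carbon on C5, which is the trans ring-fusion relationship.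

**Step 4**
Reactants: 7 (1R,4R,5R)-4-[3-(benzyloxy)propyl]-4,6,6-trimethylbicyclo[3.1.1]heptan-2-one; 3 methyl (3R)-3-methyl-5-oxopentanoate
Product: 10 methyl (3R,5Z)-5-[(1R,4S,5S)-4-[3-(benzyloxy)propyl]-4,6,6-trimethyl-2-oxobicyclo[3.1.1]heptan-3-ylidene]-3-methylpentanoate, via aldol adduct 8 (not isolated), via aldol mesylate 9 (not isolated)
Conditions: LiN(i-Pr)2, THF, −78 °C; 3; MsCl, −78 to 0 °C; DBU, 0 to 40 °C
Reagents that add atoms: none
Why: Directed aldol addition of the only possible enolate (the other α-carbon is a bridgehead), then mesylation and E1cB elimination (aldol condensation); the two aldol stereocentres are erased and the alkene geometry has no consequence for step 5.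

**Step 5**
Reactants: 10 the alkylidene ketone benzyl ether
Product: 11 methyl (3R)-5-[(1R,3R,4S,5S)-4-(3-hydroxypropyl)-4,6,6-trimethyl-2-oxobicyclo[3.1.1]heptan-3-yl]-3-methylpentanoate
Conditions: H2 (4 atm), 10% Pd/C, EtOAc–EtOH, rt
Reagents that add atoms: none
Why: Heterogeneous hydrogenation of the exocyclic enone with concurrent hydrogenolysis of the benzyl ether; hydrogen should be delivered from the methylene-bridge face, away from the CMe2 bridge (the bias seen in the hydrogenation of pinocarvone to isopinocamphone), which sets C9 with its chain syn to the CMe2 bridge and cis to the C10 methyl.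

**Step 6**
Reactants: 11 the hydroxy ketone
Product: 12 methyl (3R)-5-[(1R,2S,3R,4S,5S)-4-(3-hydroxypropyl)-4,6,6-trimethylspiro[bicyclo[3.1.1]heptane-2,2'-oxiran]-3-yl]-3-methylpentanoate
Conditions: Me3S+ I− (3.3 equiv), KN(SiMe3)2 (3.0 equiv), THF, −10 °C to rt
Reagents that add atoms: trimethylsulfonium iodide, C[S+](C)C.[I-] (acts as dimethylsulfonium methylide, C[S+](C)[CH2-])
Why: Corey–Chaykovsky epoxidation; the sulfonium ylide should add to the ketone (anti to the CMe2 bridge) faster than it enolizes it, the ylide is too weak a base to enolize the ester, and the new spiro centre is erased in step 8.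

**Step 7**
Reactants: 12 the spiro-epoxy alcohol
Product: 13 methyl (3R)-5-[(1R,2S,3R,4S,5S)-4,6,6-trimethyl-4-(3-oxopropyl)spiro[bicyclo[3.1.1]heptane-2,2'-oxiran]-3-yl]-3-methylpentanoate
Conditions: Pr4N[RuO4] (5 mol %), N-methylmorpholine N-oxide, 4 Å molecular sieves, CH2Cl2, rt
Reagents that add atoms: none
Why: Ley–Griffith oxidation under neutral, anhydrous conditions converts the primary alcohol into the aldehyde without opening the acid-labile spiro-epoxide.

**Step 8**
Reactants: 13 the spiro-epoxy aldehyde
Product: 14 methyl (13R)-3β,17-dihydroxylabd-7-en-15-oate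
Conditions: Cp2TiCl2 (2.5 equiv), Mn dust, THF, rt (gives Cp2TiCl); this solution added slowly to 13 and 2,4,6-collidine in THF (0.005 M), rt; then aq NaH2PO4
Reagents that add atoms: none
Why: Proposed new method: Cp2TiCl (trivalent titanium) opens the spiro-epoxide homolytically to the tertiary C8 radical bearing C17H2–O–Ti, this cyclobutylcarbinyl radical cleaves the strained C7–C4 bond to give the C7=C8 alkene and the tertiary C4 radical, the C4 radical adds to the C3 aldehyde, and the oxygen-centred radical is captured by a second Cp2TiCl before hydrolysis to the diol. The closest known reaction types are the titanocene-mediated epoxide opening with radical cyclization onto aldehydes and ketones (Nugent–RajanBabu chemistry), the ring-opening of pinane cyclobutylcarbinyl radicals, and the 6-exo cyclization of alkyl radicals onto aldehydes. Ring A closes by 6-exo-trig attack of the C4 radical on the carbonyl carbon C3, and the trans ring fusion is already fixed by the trans arrangement of the C5–C4 and C10–C1 bonds. The new C3 stereocentre is controlled by a chair transition state with the carbonyl oxygen equatorial, away from the axial C20 methyl and the axial methyl on C4, which should give the 3β (3S) alcohol. The step needs cleavage of C7–C4 and not C7–C6 (tertiary versus primary radical) and ring closure before reduction or titanium capture of the C4 radical; these are secured by the slow capture of tertiary radicals by Cp2TiCl, by slow addition at high dilution, and by the inertness of aliphatic aldehydes toward Cp2TiCl.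

**Step 9**
Reactants: 14 methyl (13R)-3β,17-dihydroxylabd-7-en-15-oate
Product: 15 methyl (13R)-17-acetoxy-3β-hydroxylabd-7-en-15-oate (CNP0269364.1)
Conditions: Ac2O (1.1 equiv), pyridine, CH2Cl2, −20 to 0 °C
Reagents that add atoms: acetic anhydride, CC(=O)OC(C)=O
Why: Chemoselective acylation; the unhindered primary allylic C17 alcohol should react far faster than the secondary C3 alcohol, which is neopentyl next to the C4 gem-dimethyl group.

**Compound list**

1 | (R)-monomethyl 3-methylglutarate [(3R)-5-methoxy-3-methyl-5-oxopentanoic acid] | COC(=O)C[C@H](C)CC(=O)O | starting material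
2 | methyl (3R)-5-hydroxy-3-methylpentanoate | COC(=O)C[C@H](C)CCO | intermediate
3 | methyl (3R)-3-methyl-5-oxopentanoate | COC(=O)C[C@H](C)CC=O | intermediate
4 | (1R,5R)-(+)-verbenone [(1R,5R)-4,6,6-trimethylbicyclo[3.1.1]hept-3-en-2-one] | CC1=CC(=O)[C@@H]2C[C@H]1C2(C)C | starting material
5 | benzyl 3-bromopropyl ether | BrCCCOCc1ccccc1 | starting material
6 | [3-(benzyloxy)propyl]magnesium bromide | Br[Mg]CCCOCc1ccccc1 | intermediate (not isolated)
7 | (1R,4R,5R)-4-[3-(benzyloxy)propyl]-4,6,6-trimethylbicyclo[3.1.1]heptan-2-one (new chain anti to the CMe2 bridge) | C[C@@]1(CCCOCc2ccccc2)CC(=O)[C@@H]2C[C@H]1C2(C)C | intermediate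
8 | methyl (3R)-5-[(1R,4S,5S)-4-[3-(benzyloxy)propyl]-4,6,6-trimethyl-2-oxobicyclo[3.1.1]heptan-3-yl]-5-hydroxy-3-methylpentanoate (aldol adduct; ring C3 chain anti to the CMe2 bridge expected, carbinol epimers) | C[C@@]1(CCCOCc2ccccc2)[C@H](C(O)C[C@@H](C)CC(=O)OC)C(=O)[C@@H]2C[C@H]1C2(C)C | intermediate (not isolated)
9 | methanesulfonate of 8 | C[C@@]1(CCCOCc2ccccc2)[C@H](C(OS(C)(=O)=O)C[C@@H](C)CC(=O)OC)C(=O)[C@@H]2C[C@H]1C2(C)C | intermediate (not isolated)
10 | methyl (3R,5Z)-5-[(1R,4S,5S)-4-[3-(benzyloxy)propyl]-4,6,6-trimethyl-2-oxobicyclo[3.1.1]heptan-3-ylidene]-3-methylpentanoate | C[C@@]1(CCCOCc2ccccc2)/C(=C/C[C@@H](C)CC(=O)OC)C(=O)[C@@H]2C[C@H]1C2(C)C | intermediate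
11 | methyl (3R)-5-[(1R,3R,4S,5S)-4-(3-hydroxypropyl)-4,6,6-trimethyl-2-oxobicyclo[3.1.1]heptan-3-yl]-3-methylpentanoate (pentanoate chain syn to the CMe2 bridge) | C[C@@]1(CCCO)[C@@H](CC[C@@H](C)CC(=O)OC)C(=O)[C@@H]2C[C@H]1C2(C)C | intermediate
12 | methyl (3R)-5-[(1R,2S,3R,4S,5S)-4-(3-hydroxypropyl)-4,6,6-trimethylspiro[bicyclo[3.1.1]heptane-2,2'-oxiran]-3-yl]-3-methylpentanoate | C[C@@]1(CCCO)[C@@H](CC[C@@H](C)CC(=O)OC)[C@]3(CO3)[C@@H]2C[C@H]1C2(C)C | intermediate
13 | methyl (3R)-5-[(1R,2S,3R,4S,5S)-4,6,6-trimethyl-4-(3-oxopropyl)spiro[bicyclo[3.1.1]heptane-2,2'-oxiran]-3-yl]-3-methylpentanoate | C[C@@]1(CCC=O)[C@@H](CC[C@@H](C)CC(=O)OC)[C@]3(CO3)[C@@H]2C[C@H]1C2(C)C | intermediate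
14 | methyl (13R)-3β,17-dihydroxylabd-7-en-15-oate [methyl (3R)-5-[(1R,4aR,6S,8aR)-6-hydroxy-2-(hydroxymethyl)-5,5,8a-trimethyl-1,4,4a,5,6,7,8,8a-octahydronaphthalen-1-yl]-3-methylpentanoate] | COC(=O)C[C@H](C)CC[C@H]1C(CO)=CC[C@H]2C(C)(C)[C@@H](O)CC[C@]12C | intermediate
15 | methyl (13R)-17-acetoxy-3β-hydroxylabd-7-en-15-oate [methyl (3R)-5-[(1R,4aR,6S,8aR)-2-(acetoxymethyl)-6-hydroxy-5,5,8a-trimethyl-1,4,4a,5,6,7,8,8a-octahydronaphthalen-1-yl]-3-methylpentanoate] | COC(=O)C[C@H](C)CC[C@H]1C(COC(C)=O)=CC[C@H]2C(C)(C)[C@@H](O)CC[C@]12C | target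

**Step count**

Total step count: 9. Longest linear sequence: 8 steps (steps 1, 2, 4, 5, 6, 7, 8, 9, from 1); from verbenone the sequence is 7 steps (steps 3 to 9).

**Steps most likely to fail**

Step 8 (Proposed new method). Three processes may intervene: reduction or titanium capture of the tertiary C4 radical (with loss of a β-hydrogen) before ring A closes; direct attack of the C8 radical on the aldehyde before the cyclobutane opens; and Lewis-acid-induced ionic rearrangement of the spiro-epoxide. The fallback uses known chemistry, sets out from 13 and returns at 14. Compound 13 is treated with an excess of Cp2TiCl at high concentration, conditions that deliberately favour capture of the C4 radical and β-hydrogen loss (the known titanocene isomerization mode of epoxides), to give methyl (3R)-5-[(1R,5S,6S)-2-(hydroxymethyl)-6-methyl-6-(3-oxopropyl)-5-(prop-1-en-2-yl)cyclohex-2-en-1-yl]-3-methylpentanoate F1. Its isopropenyl group is then closed onto the aldehyde by iron-hydride hydrogen-atom-transfer reductive cyclization (Fe(acac)3, PhSiH3, EtOH, 60 °C), which forms the same C3–C4 bond through the same C4 radical and should give 14.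

Step 5. The risk is poor or reversed facial selectivity of hydrogen delivery at C9, because the C10 propyl chain sits on the methylene-bridge face and may offset the bias of the CMe2 bridge. If reagents prove to prefer the CMe2 face, the fallback forms the C9–C11 bond, instead of the C9–H bond, on that preferred face. It sets out from 7 and 2 and returns at 11. Alcohol 2 is converted (I2, PPh3, imidazole) into methyl (3S)-5-iodo-3-methylpentanoate F2. The lithium enolate of 7 (LiN(i-Pr)2, THF–DMPU) is alkylated with it to give methyl (3R)-5-[(1R,3R,4S,5S)-4-[3-(benzyloxy)propyl]-4,6,6-trimethyl-2-oxobicyclo[3.1.1]heptan-3-yl]-3-methylpentanoate F3, and hydrogenolysis (H2, Pd/C) should give 11.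

Step 6. The risk is enolization of the hindered ketone by the basic ylide, with epimerization at C9, or slow addition to the carbonyl group.

**Further compounds**

F1 | step 8 | methyl (3R)-5-[(1R,5S,6S)-2-(hydroxymethyl)-6-methyl-6-(3-oxopropyl)-5-(prop-1-en-2-yl)cyclohex-2-en-1-yl]-3-methylpentanoate | COC(=O)C[C@H](C)CC[C@H]1C(CO)=CC[C@@H](C(C)=C)[C@]1(C)CCC=O
F2 | step 5 | methyl (3S)-5-iodo-3-methylpentanoate | COC(=O)C[C@H](C)CCI
F3 | step 5 | methyl (3R)-5-[(1R,3R,4S,5S)-4-[3-(benzyloxy)propyl]-4,6,6-trimethyl-2-oxobicyclo[3.1.1]heptan-3-yl]-3-methylpentanoate | C[C@@]1(CCCOCc2ccccc2)[C@@H](CC[C@@H](C)CC(=O)OC)C(=O)[C@@H]2C[C@H]1C2(C)C
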